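## Structural features

Compound 28 has three rings. Ring A is a hexasubstituted phloroglucinol arene, ring B is a 2,2-dimethyl-2H-pyran fused to it (O1 on C8a, alkene carbon C4 on C4a), and ring C is a dearomatised acetylphloroglucinol (a 2-acetyl-3,5-dihydroxycyclohexa-2,5-dienone) that hangs from C6 of ring A through one CH2 group. Ring A carries the butanoyl group on C8, beside the pyran oxygen, and free hydroxyls on C5 and C7, which flank the bridge and chelate the neighbouring carbonyl groups. The only stereocentre is C4 of ring C, a quaternary carbon bearing methyl and (E)-geranyl. It has no stereogenic neighbour, and its ring neighbours C3 and C5 differ only one atom further out (acetyl on C2, bridge on C6), so no relay of chirality is possible. The fragile parts are the styrene-type enol ether of ring B (acid, electrophiles), the geranyl diene next to enolic hydroxyls (acid-induced cycloetherification, E/Z integrity) and the β-triketone of ring C (retro-Claisen cleavage by alkoxide). The real difficulty is regiochemical: three like oxygens on ring A must be matched with the pyran, the acyl group and the bridge, and two hindered, chelated halves must then be joined. The key step exploits the fact that O1 and C4 sit on adjacent arene carbons, C4a next to the oxygenated C5 and C8a next to C8. An aryne spanning C4a and C8a, polarised by the C5 oxygen, takes up both atoms of one carbonyl group in a single orientation and leaves C8 open for the butanoyl group.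

## Logic of the disconnections

**28 to 21 and 26.** The bond cut joins the bridging CH2 to C6 of ring C, and the CH2 carbon returns to the aldehyde level on ring A. A methylene between an enolised 1,3-dione carbon and an ortho-hydroxyaryl group is what a Knoevenagel condensation followed by conjugate reduction leaves behind. The cut gives two halves of similar size, one carrying the orientation problem (21) and one the stereocentre (26). The forward step must condense at an aldehyde flanked by two chelating hydroxyls, reduce only the arylidene intermediate 27, and run without acid, which the geranyl group and ring B would not tolerate.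

**26 to 25, then 25 to 23 and 24.** No bond is cut between 26 and 25: 25 is the racemate and 26 is taken from it by resolution. 25 is cut at the bond from the quaternary carbon to the geranyl CH2, which turns ring C back into an aromatic, achiral acylphloroglucinol (23) and an allylic bromide (24). The gain is the whole of ring C in one step from an arene. The demands are alkylation at the methyl-bearing carbon rather than at the free arene carbon or at oxygen, and survival of the E alkene. The price is a stereocentre formed without control.

**23 to 22.** The aryl–acetyl bond is cut. The two open positions of 22 are equivalent, so the forward acylation has no regiochemical question and only has to stop after one acyl group.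

**21 to 20, then 20 to 16 and 17.** The two O–CH2 bonds of the MOM ethers are restored, then the bond between C8 and the butanoyl carbonyl is cut. With C6 occupied, C8 carries the only arene hydrogen of 16 and lies between two oxygens, so directed metalation must find it. The demands are that the aldehyde be masked while the aryllithium exists and that acylation stop at the ketone.

**16 to 14.** The C6–CHO bond is cut. This removes the last non-oxygen substituent from ring A and leaves a chromene whose two open positions differ only in their neighbours. The forward metalation must choose C6, between the two MOM ethers, over C8.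

**14 to 9 and 10.** Three bonds are cut together, C8a–O1, C4a–C4 and O1–C2, which opens ring B and leaves an aryne precursor and a five-carbon enal. The reason is the ortho relationship of O1 and C4 and the single oxygen beside C4a, which lets a polarised aryne accept the C=O group in one sense only. The forward step must release the aryne slowly under conditions the MOM ethers tolerate, put the carbonyl oxygen on the carbon remote from the ether, and let the benzoxete open and re-close before anything else captures it.

**9 to 7 to 3 to 2 to 1.** The S–O bond of the triflate, the carbamate C–O bond, the aryl–silicon bond and the two MOM acetal bonds are cut in turn, each removing one group from the phloroglucinol core. The demands are silylation between the carbamate and a MOM ether (not between the two MOM ethers), removal of the carbamate without touching the C–Si bond, and acceptance that the first step cannot distinguish the three hydroxyls and is statistical.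

## Other disconnections considered

Alternative 1: The cut is the arene bond C7–C8 of ring A, with ring B left for later: the benzene ring is grown last on a chain already attached to the bridge.
- **Forward step:** Mg(OMe)2 would open the pyrone ring of A1 by methanolysis, and the magnesium-held methylene between the butanoyl carbonyl and the next ketone would attack the new ester carbonyl (Claisen condensation) and aromatise to A2.
- **In favour:** the bridge and the quaternary centre are in place before the arene exists, so no late union of two hindered halves is needed. The arene needs no protecting groups and no organolithium chemistry.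
- **Against:** A2 still lacks ring B. Annulation of 10 on its single free arene carbon could close through either flanking hydroxyl, and nothing in A2 decides between them. The Mg(OMe)2 step would also have to spare the β-triketone of ring C and avoid the competing aldol folding of the opened chain.
- **Comparison:** on structure it leaves open exactly the orientation that the aryne step fixes. On mechanism an anionic acyl transfer replaces a pericyclic cascade, and both are well founded. On step economy it would be the equal or the better of the chosen plan if the last annulation were selective, and on convergence at the bridge it is the better.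

Alternative 2: The cut is the bond between C6 and C5 of ring C (the bridge-bearing carbon and the carbonyl carbon on the quaternary centre).
- **Forward step:** the dianion of diketo ester A4, whose terminal carbon already carries the chromenylmethyl group, would close onto the methyl ester at the quaternary carbon (Dieckmann-type Claisen condensation) to give A5. The stereocentre would be set beforehand by enzymatic hydrolysis of one of the two enantiotopic ester groups of A3.
- **In favour:** the quaternary centre comes from a catalytic desymmetrisation that uses all the material. The bridge bond is made by enolate alkylation rather than by condensation at a deactivated aldehyde.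
- **Against:** A5 has neither the acetyl nor the butanoyl group. C-acetylation of the trione would compete with O-acylation, and butanoylation of C8 would need an aryllithium beside an acidic trione, which forces more protection. The MOM ethers would then be removed by acid with the geranyl group and the enols present. The MOM-protected chromene must still be made, and this alternative offers nothing new for it.
- **Comparison:** on structure it solves the stereocentre and leaves the orientation of ring B to other means, the reverse of the chosen plan. On mechanism both rest on known reaction types. On the stereocentre it is the better, because the chosen plan resolves a racemate. On step economy it is the worse, being a long linear sequence.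

Alternative 3: The cut is the bond between C2 and C3 of ring C (the acetyl-bearing carbon and the carbonyl carbon on the quaternary centre).
- **Forward step:** Mg(OMe)2 would open the lactone of pyrandione A6 by methanolysis, and the former acetonyl CH2, now between two ketones, would attack the ester carbonyl to close the carbocycle and give A7, the same compound as 26.
- **In favour:** it delivers exactly the partner of the last step with the stereocentre fixed before the ring exists (again from A3). It has neither the site-selectivity problem of an alkylative dearomatisation nor the loss of half the material in a resolution.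
- **Against:** it does not address ring B, so the orientation problem remains. Reaching A6 from A3 takes more operations than the three steps that lead to 26 here. The opened chain could also fold by aldol condensation towards a resorcinol.
- **Comparison:** on structure the two are complementary, since they address different halves. On stereocontrol and material economy at the quaternary centre the alternative is the better. On step count to 26 the chosen plan is shorter. Mechanistically both are sound, and a close variant of this chemistry is kept as the fallback for step 10.

Key step: step 5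

Assumption: ring C is written throughout in the enol form drawn for 28. The CIP descriptor of the quaternary carbon depends on the ranking of its ring neighbours (R in 26 and 28, S in 27), although its spatial arrangement never changes.

## Route

Step 1
Reactants: 1 phloroglucinol (benzene-1,3,5-triol)
Product: 2 3,5-bis(methoxymethoxy)phenol
Conditions: MOMCl (2.0 equiv), i-Pr2NEt, THF–DMF, 0 °C → rt
Reagents that add atoms: chloromethyl methyl ether, COCCl
Why: O-alkylation of the phenoxide by an α-chloro ether (acetal formation); the reaction is statistical, so the bis-ether is separated by chromatography and the mono- and tris-ethers are returned to the pool.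

Step 2
Reactants: 2 3,5-bis(methoxymethoxy)phenol
Product: 3 3,5-bis(methoxymethoxy)phenyl N-(propan-2-yl)carbamate
Conditions: i-PrNCO, Et3N (cat.), CH2Cl2, rt
Reagents that add atoms: isopropyl isocyanate, CC(C)N=C=O
Why: Base-catalysed addition of the phenol to the isocyanate (carbamoylation); the secondary carbamate is the strongest ortho-director on the ring and, unlike a tertiary one, can later be removed by mild base.

Step 3
Reactants: 3 3,5-bis(methoxymethoxy)phenyl N-(propan-2-yl)carbamate
Product: 7 3,5-bis(methoxymethoxy)-2-(trimethylsilyl)phenyl N-(propan-2-yl)carbamate, via N-silyl carbamate 4 (not isolated), via ortho-lithiated carbamate 5 (not isolated), via C-silylated N-silyl carbamate 6 (not isolated)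
Conditions: TBSOTf, TMEDA, Et2O, 0 °C → rt; n-BuLi, TMEDA, −78 °C; TMSCl, −78 °C → rt; aq. NH4Cl
Reagents that add atoms: chlorotrimethylsilane, C[Si](C)(C)Cl
Why: Directed ortho-metalation: N-silylation masks the N–H, n-BuLi removes the hydrogen between the carbamate and a MOM ether (two equivalent positions, both directors cooperating, the carbamate outranking the pair of MOM ethers that flank C4), and TMSCl traps the aryllithium. The low temperature holds back the anionic ortho-Fries shift, and the N–Si bond is hydrolysed on work-up.

Step 4
Reactants: 7 3,5-bis(methoxymethoxy)-2-(trimethylsilyl)phenyl N-(propan-2-yl)carbamate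
Product: 9 3,5-bis(methoxymethoxy)-2-(trimethylsilyl)phenyl trifluoromethanesulfonate, via silyl phenol 8 (not isolated)
Conditions: DBU, Et2NH, MeCN, 40 °C; then PhNTf2, rt
Reagents that add atoms: N-phenylbis(trifluoromethanesulfonimide), O=S(=O)(N(c1ccccc1)S(=O)(=O)C(F)(F)F)C(F)(F)F
Why: E1cB cleavage of the secondary carbamate (DBU removes the N–H, the phenoxide of 8 is expelled and the isocyanate is scavenged by Et2NH as a urea), then O-sulfonylation of the phenoxide by PhNTf2 in the same flask. The medium is free of acid and fluoride, so the MOM ethers and the C–Si bond stay.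

Step 5
Reactants: 9 3,5-bis(methoxymethoxy)-2-(trimethylsilyl)phenyl trifluoromethanesulfonate; 10 3-methylbut-2-enal
Product: 14 5,7-bis(methoxymethoxy)-2,2-dimethyl-2H-chromene, via aryne 11 (not isolated), via benzoxete 12 (not isolated), via ortho-quinone methide 13 (not isolated)
Conditions: CsF (3 equiv), 10 (3 equiv), MeCN, rt, slow addition of 9
Reagents that add atoms: none
Why: Fluoride attacks silicon and the aryl anion expels triflate, releasing aryne 11 at low stationary concentration. The MOM ether beside one aryne carbon withdraws inductively and distorts the triple bond, so the remote carbon (the later C8a) is the electrophilic terminus and takes the carbonyl oxygen of 10; the aryl anion thus formed sits next to the ether, is stabilised by it, and collapses onto the oxocarbenium carbon to give benzoxete 12, a stepwise formal [2+2] that closes the four-membered ring by anion–cation combination. Strain-driven electrocyclic opening of 12 gives ortho-quinone methide 13, an oxatriene, which closes ring B by thermal, disrotatory oxa-6π electrocyclisation onto the dimethyl-substituted carbon and restores aromaticity. The closest known reaction type is the fluoride-triggered insertion of arynes into the C=O bond of formamides and α,β-unsaturated aldehydes, which leads to 2H-chromenes. No stereocentre remains in 14: the benzoxete carbon is stereogenic only in passing and C2 carries two methyl groups. The selectivity needed is the orientation of C=O across the aryne (O to C8a, C to C4a), and the single flanking MOM ether secures it. Addition occurs at the carbonyl and not at the β-carbon because the oxygen is the nucleophile, and the excess of 10 together with slow release of 11 suppresses capture of 13 by a second aryne.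

Step 6
Reactants: 14 5,7-bis(methoxymethoxy)-2,2-dimethyl-2H-chromene
Product: 16 5,7-bis(methoxymethoxy)-2,2-dimethyl-2H-chromene-6-carbaldehyde, via 6-lithiochromene 15 (not isolated)
Conditions: n-BuLi, THF, 0 °C; DMF, 0 °C → rt; aq. NH4Cl
Reagents that add atoms: N,N-dimethylformamide, CN(C)C=O
Why: Directed ortho-metalation then formylation: the C6 hydrogen lies between two chelating MOM ethers and should be removed in preference to the C8 hydrogen, which has one MOM ether and the less basic ring-bound ether oxygen beside it. Aryllithium 15 adds to DMF and the aldehyde is released on aqueous work-up.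

Step 7
Reactants: 16 5,7-bis(methoxymethoxy)-2,2-dimethyl-2H-chromene-6-carbaldehyde; 17 N-methoxy-N-methylbutanamide
Product: 20 8-butanoyl-5,7-bis(methoxymethoxy)-2,2-dimethyl-2H-chromene-6-carbaldehyde, via amino alkoxide 18 (not isolated), via 8-lithio amino alkoxide 19 (not isolated)
Conditions: LiN(Me)CH2CH2NMe2 (from MeNHCH2CH2NMe2, n-BuLi), THF, −20 °C; n-BuLi, −20 → 0 °C; 17, −78 → 0 °C; aq. NH4Cl
Reagents that add atoms: none
Why: In situ protection, directed ortho-metalation and acylation: the lithium amide adds to the aldehyde to give α-amino alkoxide 18, which is inert to n-BuLi; the only remaining arene hydrogen (C8, between a MOM ether and O1) is lithiated to 19, and its addition to the N-methoxy-N-methylamide stops at the chelated tetrahedral adduct, so no tertiary alcohol forms. Aqueous work-up returns the aldehyde and frees the ketone.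

Step 8
Reactants: 20 8-butanoyl-5,7-bis(methoxymethoxy)-2,2-dimethyl-2H-chromene-6-carbaldehyde
Product: 21 8-butanoyl-5,7-dihydroxy-2,2-dimethyl-2H-chromene-6-carbaldehyde
Conditions: HCl (3 M aq.), MeOH, 40 °C
Reagents that add atoms: none
Why: Acid-catalysed acetal methanolysis of both MOM ethers; each sits ortho to a carbonyl group that chelates the freed phenol, so cleavage should proceed at an acidity and temperature that the 2H-chromene tolerates. The geranyl group is not yet present, which is why deprotection precedes the union.

Step 9
Reactants: 22 2-methylbenzene-1,3,5-triol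
Product: 23 1-(2,4,6-trihydroxy-3-methylphenyl)ethan-1-one
Conditions: AcCl, AlCl3, CH2Cl2–PhNO2, 0 °C → rt; aq. HCl
Reagents that add atoms: acetyl chloride, CC(=O)Cl
Why: Friedel–Crafts acylation; the two free positions of 22 are equivalent, and the first acyl group deactivates the ring and binds AlCl3, so monoacylation should be clean.

Step 10
Reactants: 23 1-(2,4,6-trihydroxy-3-methylphenyl)ethan-1-one; 24 geranyl bromide ((2E)-1-bromo-3,7-dimethylocta-2,6-diene)
Product: 25 rac-2-acetyl-4-[(2E)-3,7-dimethylocta-2,6-dien-1-yl]-3,5-dihydroxy-4-methylcyclohexa-2,5-dien-1-one
Conditions: KOH (10% aq.), 0 °C → rt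
Reagents that add atoms: none
Why: Alkylative dearomatisation: the phloroglucinolate is C-alkylated by SN2 displacement at the primary allylic bromide (E geometry kept) at the methyl-bearing carbon, which cannot re-aromatise and settles as the cross-conjugated triketone. The quaternary stereocentre forms without facial control, so 25 is racemic; material alkylated at the free arene carbon or at oxygen is removed by chromatography.

Step 11
Reactants: 25 rac-2-acetyl-4-[(2E)-3,7-dimethylocta-2,6-dien-1-yl]-3,5-dihydroxy-4-methylcyclohexa-2,5-dien-1-one
Product: 26 (4R)-2-acetyl-4-[(2E)-3,7-dimethylocta-2,6-dien-1-yl]-3,5-dihydroxy-4-methylcyclohexa-2,5-dien-1-one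
Conditions: preparative SFC, amylose tris(3,5-dimethylphenylcarbamate) phase, CO2–MeOH (0.1% HCO2H)
Reagents that add atoms: none
Why: Resolution of the racemate by chromatography on a chiral stationary phase; the stereocentre is quaternary and cannot racemise by enolisation. The (4R) antipode is to be identified by comparing its electronic circular dichroism with the calculated spectrum before use.

Step 12
Reactants: 21 8-butanoyl-5,7-dihydroxy-2,2-dimethyl-2H-chromene-6-carbaldehyde; 26 (4R)-2-acetyl-4-[(2E)-3,7-dimethylocta-2,6-dien-1-yl]-3,5-dihydroxy-4-methylcyclohexa-2,5-dien-1-one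
Product: 28 (4R)-2-acetyl-6-[(8-butanoyl-5,7-dihydroxy-2,2-dimethyl-2H-chromen-6-yl)methyl]-4-[(2E)-3,7-dimethylocta-2,6-dien-1-yl]-3,5-dihydroxy-4-methylcyclohexa-2,5-dien-1-one, via arylidene trione 27 (not isolated)
Conditions: L-proline (20 mol %), Hantzsch ester (1.2 equiv), EtOH, 40 °C
Reagents that add atoms: none
Why: Reductive Knoevenagel coupling: proline activates the aldehyde as an iminium ion, C6 of 26 adds and eliminates to arylidene trione 27, a strongly polarised acceptor that takes a hydride from the Hantzsch ester at the benzylic carbon. The dihydropyridine should not reduce the ketones, the chromene or the geranyl alkenes, and no acid or strong base is present. The quaternary centre of 26 is carried through untouched and no new stereocentre forms.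

## Compound list

1 | phloroglucinol (benzene-1,3,5-triol) | Oc1cc(O)cc(O)c1 | starting material
2 | 3,5-bis(methoxymethoxy)phenol | COCOc1cc(O)cc(OCOC)c1 | intermediate
3 | 3,5-bis(methoxymethoxy)phenyl N-(propan-2-yl)carbamate | COCOc1cc(OCOC)cc(OC(=O)NC(C)C)c1 | intermediate
4 | 3,5-bis(methoxymethoxy)phenyl N-[tert-butyl(dimethyl)silyl]-N-(propan-2-yl)carbamate | COCOc1cc(OCOC)cc(OC(=O)N(C(C)C)[Si](C)(C)C(C)(C)C)c1 | intermediate (not isolated)
5 | [2-({[tert-butyl(dimethyl)silyl](propan-2-yl)carbamoyl}oxy)-4,6-bis(methoxymethoxy)phenyl]lithium | COCOc1cc(OCOC)c([Li])c(OC(=O)N(C(C)C)[Si](C)(C)C(C)(C)C)c1 | intermediate (not isolated)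
6 | 3,5-bis(methoxymethoxy)-2-(trimethylsilyl)phenyl N-[tert-butyl(dimethyl)silyl]-N-(propan-2-yl)carbamate | COCOc1cc(OCOC)c([Si](C)(C)C)c(OC(=O)N(C(C)C)[Si](C)(C)C(C)(C)C)c1 | intermediate (not isolated)
7 | 3,5-bis(methoxymethoxy)-2-(trimethylsilyl)phenyl N-(propan-2-yl)carbamate | COCOc1cc(OCOC)c([Si](C)(C)C)c(OC(=O)NC(C)C)c1 | intermediate
8 | 3,5-bis(methoxymethoxy)-2-(trimethylsilyl)phenol | COCOc1cc(OCOC)c([Si](C)(C)C)c(O)c1 | intermediate (not isolated)
9 | 3,5-bis(methoxymethoxy)-2-(trimethylsilyl)phenyl trifluoromethanesulfonate | COCOc1cc(OCOC)c([Si](C)(C)C)c(OS(=O)(=O)C(F)(F)F)c1 | intermediate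
10 | 3-methylbut-2-enal | CC(C)=CC=O | starting material
11 | 3,5-bis(methoxymethoxy)benzyne (1,2-didehydro-3,5-bis(methoxymethoxy)benzene) | COCOC1=CC#CC(OCOC)=C1 | intermediate (not isolated)
12 | 3,5-bis(methoxymethoxy)-2-(2-methylprop-1-en-1-yl)-2H-benzo[b]oxete (racemic) | CC(C)=CC1Oc2cc(OCOC)cc(OCOC)c12 | intermediate (not isolated)
13 | 3,5-bis(methoxymethoxy)-6-(3-methylbut-2-en-1-ylidene)cyclohexa-2,4-dien-1-one | CC(C)=CC=C1C(=O)C=C(OCOC)C=C1OCOC | intermediate (not isolated)
14 | 5,7-bis(methoxymethoxy)-2,2-dimethyl-2H-chromene | CC1(C)C=Cc2c(OCOC)cc(OCOC)cc2O1 | intermediate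
15 | [5,7-bis(methoxymethoxy)-2,2-dimethyl-2H-chromen-6-yl]lithium | CC1(C)C=Cc2c(OCOC)c([Li])c(OCOC)cc2O1 | intermediate (not isolated)
16 | 5,7-bis(methoxymethoxy)-2,2-dimethyl-2H-chromene-6-carbaldehyde | CC1(C)C=Cc2c(OCOC)c(C=O)c(OCOC)cc2O1 | intermediate
17 | N-methoxy-N-methylbutanamide | CCCC(=O)N(C)OC | starting material
18 | lithium [5,7-bis(methoxymethoxy)-2,2-dimethyl-2H-chromen-6-yl]{[2-(dimethylamino)ethyl](methyl)amino}methanolate (racemic) | CC1(C)C=Cc2c(OCOC)c(C(O[Li])N(C)CCN(C)C)c(OCOC)cc2O1 | intermediate (not isolated)
19 | lithium {[2-(dimethylamino)ethyl](methyl)amino}[8-lithio-5,7-bis(methoxymethoxy)-2,2-dimethyl-2H-chromen-6-yl]methanolate (racemic) | CC1(C)C=Cc2c(OCOC)c(C(O[Li])N(C)CCN(C)C)c(OCOC)c([Li])c2O1 | intermediate (not isolated)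
20 | 8-butanoyl-5,7-bis(methoxymethoxy)-2,2-dimethyl-2H-chromene-6-carbaldehyde | CCCC(=O)c1c(OCOC)c(C=O)c(OCOC)c2C=CC(C)(C)Oc12 | intermediate
21 | 8-butanoyl-5,7-dihydroxy-2,2-dimethyl-2H-chromene-6-carbaldehyde | CCCC(=O)c1c(O)c(C=O)c(O)c2C=CC(C)(C)Oc12 | intermediate
22 | 2-methylbenzene-1,3,5-triol | Cc1c(O)cc(O)cc1O | starting material
23 | 1-(2,4,6-trihydroxy-3-methylphenyl)ethan-1-one | CC(=O)c1c(O)cc(O)c(C)c1O | intermediate
24 | geranyl bromide ((2E)-1-bromo-3,7-dimethylocta-2,6-diene) | CC(C)=CCC/C(C)=C/CBr | starting material
25 | rac-2-acetyl-4-[(2E)-3,7-dimethylocta-2,6-dien-1-yl]-3,5-dihydroxy-4-methylcyclohexa-2,5-dien-1-one | CC(=O)C1=C(O)C(C)(C/C=C(\C)CCC=C(C)C)C(O)=CC1=O | intermediate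
26 | (4R)-2-acetyl-4-[(2E)-3,7-dimethylocta-2,6-dien-1-yl]-3,5-dihydroxy-4-methylcyclohexa-2,5-dien-1-one | C1=C(O)[C@@](C)(C/C=C(\C)CCC=C(C)C)C(O)=C(C(C)=O)C1=O | intermediate
27 | (4S)-2-acetyl-6-[(8-butanoyl-5,7-dihydroxy-2,2-dimethyl-2H-chromen-6-yl)methylidene]-4-[(2E)-3,7-dimethylocta-2,6-dien-1-yl]-3-hydroxy-4-methylcyclohex-2-ene-1,5-dione (methylidene geometry not defined) | CCCC(=O)c1c(O)c(C=C2C(=O)[C@@](C)(C/C=C(\C)CCC=C(C)C)C(O)=C(C(C)=O)C2=O)c(O)c2C=CC(C)(C)Oc12 | intermediate (not isolated)
28 | (4R)-2-acetyl-6-[(8-butanoyl-5,7-dihydroxy-2,2-dimethyl-2H-chromen-6-yl)methyl]-4-[(2E)-3,7-dimethylocta-2,6-dien-1-yl]-3,5-dihydroxy-4-methylcyclohexa-2,5-dien-1-one | CCCC(=O)c1c(O)c(CC2=C(O)[C@@](C)(C/C=C(\C)CCC=C(C)C)C(O)=C(C(C)=O)C2=O)c(O)c2c1OC(C)(C)C=C2 | target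

## Step count and least certain steps

Total: 12 steps. Longest linear sequence: 9 steps (steps 1 to 8 and step 12, from 1). The branch to 26 (steps 9 to 11) joins in step 12.

**Step 5 (key step).** The most likely failure is consumption of the aryne along paths other than carbonyl addition, namely capture of 13 by a second aryne or self-condensation of the aryne. The cause is that the aldehyde oxygen is a weak nucleophile. Loss of orientation is less likely, because 3-alkoxyarynes are reliably attacked at the remote carbon. Fallback: abandon the aryne and close ring B by condensing a phenol with the enal. Phenol 2 and 10 (ethylenediammonium diacetate, toluene, reflux) would undergo Knoevenagel-type C-alkylation ortho to the hydroxyl and dehydration to the same intermediate 13, followed by the same oxa-6π closure. The two ortho positions of 2 are equivalent, so 14 is the only chromene possible. This fallback sets out from 2, returns at 14, is shorter than steps 2 to 5, and makes no compound outside the list (F0).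

**Step 10.** The most likely failure is loss of site selectivity: alkylation at the free arene carbon (which re-aromatises) and at oxygen compete with attack at the methyl-bearing carbon, because all are positions of one delocalised anion. In addition the step gives a racemate, half of which is lost in step 11. Fallback: build ring C from an open chain with the stereocentre set first.
- Dimethyl methylmalonate is alkylated with 24 (NaH, THF) to dimethyl 2-[(2E)-3,7-dimethylocta-2,6-dien-1-yl]-2-methylpropanedioate F1.
- Pig liver esterase (pH 7.5 buffer) hydrolyses one enantiotopic ester group. By analogy with long-chain 2-alkyl-2-methylmalonates the product is expected to be (2R)-2-[(2E)-3,7-dimethylocta-2,6-dien-1-yl]-3-methoxy-2-methyl-3-oxopropanoic acid F2.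
- After activation with 1,1′-carbonyldiimidazole, F2 acylates the terminal carbon of the acetylacetone dianion (NaH, then n-BuLi, THF) to give methyl (2R)-2-[(2E)-3,7-dimethylocta-2,6-dien-1-yl]-2-methyl-3,5,7-trioxooctanoate F3.
- Mg(OMe)2 in MeOH closes the ring by Claisen condensation of the methylene next to the acetyl group onto the ester, giving 26.

Should the enzyme hydrolyse the other ester group, the two carboxyl groups exchange roles: the acid is attached to the central carbon of acetylacetone and the ring is closed from the acetyl methyl group. The fallback sets out from 24, returns at 26, and makes steps 9 to 11 unnecessary.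

**Step 12.** The most likely failure is slow condensation at the aldehyde, which is flanked by two chelating hydroxyls and deactivated as a vinylogous acid. Reduction then lags, and 27 is diverted into hemiketal closure with a neighbouring phenol or into addition of a second molecule of 26. Fallback: change the electrophile from an aldehyde to a benzylic alcohol that ionises on warming. 21 is reduced with NaBH4 (MeOH, 0 °C; the aldehyde is the more electrophilic of the two chelated carbonyls) to 1-[5,7-dihydroxy-6-(hydroxymethyl)-2,2-dimethyl-2H-chromen-8-yl]butan-1-one F4. Warmed with 26 (NaOAc, toluene, 80 °C), F4 loses water and is captured at the benzylic carbon by C6 of 26 in a conjugate addition, giving 28. The fallback sets out from 21 and returns at 28.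

**Step 6.** The most likely failure is metalation at C8 in competition with C6, because both hydrogens lie between two oxygens and only the number of MOM neighbours differs. Fallback, for the case that C8 is preferred: introduce the two carbon groups in the opposite order and at the alcohol oxidation level. 14 is lithiated (n-BuLi, THF, 0 °C) and quenched with butanal to give 1-[5,7-bis(methoxymethoxy)-2,2-dimethyl-2H-chromen-8-yl]butan-1-ol F5. A second metalation (n-BuLi, 2.2 equiv; alkoxide, then the one remaining arene hydrogen at C6) and DMF give 8-(1-hydroxybutyl)-5,7-bis(methoxymethoxy)-2,2-dimethyl-2H-chromene-6-carbaldehyde F6. Oxidation of the secondary alcohol with Dess–Martin periodinane (NaHCO3, CH2Cl2) gives 20. The fallback sets out from 14 and returns at 20.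

**Step 7.** The most likely failures are incomplete metalation at C8 of the electron-rich amino alkoxide 18, and proton transfer from the α-CH2 of 17 to the hindered aryllithium 19 in place of addition. Fallback: an isolable acetal and an aldehyde electrophile. 16 is converted (HC(OMe)3, pyridinium p-toluenesulfonate cat., MeOH, rt) into 6-(dimethoxymethyl)-5,7-bis(methoxymethoxy)-2,2-dimethyl-2H-chromene F7. Lithiation (n-BuLi, THF, 0 °C) and addition to butanal give 1-[6-(dimethoxymethyl)-5,7-bis(methoxymethoxy)-2,2-dimethyl-2H-chromen-8-yl]butan-1-ol F8. Dess–Martin periodinane (NaHCO3, CH2Cl2) gives 1-[6-(dimethoxymethyl)-5,7-bis(methoxymethoxy)-2,2-dimethyl-2H-chromen-8-yl]butan-1-one F9. The acid of step 8 then removes the acetal together with both MOM ethers and gives 21. The fallback sets out from 16 and returns at 21.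

## Further compounds

F0 | step 5 | none | none
F1 | step 10 | dimethyl 2-[(2E)-3,7-dimethylocta-2,6-dien-1-yl]-2-methylpropanedioate | COC(=O)C(C)(C/C=C(\C)CCC=C(C)C)C(=O)OC
F2 | step 10 | (2R)-2-[(2E)-3,7-dimethylocta-2,6-dien-1-yl]-3-methoxy-2-methyl-3-oxopropanoic acid | OC(=O)[C@@](C)(C/C=C(\C)CCC=C(C)C)C(=O)OC
F3 | step 10 | methyl (2R)-2-[(2E)-3,7-dimethylocta-2,6-dien-1-yl]-2-methyl-3,5,7-trioxooctanoate | CC(=O)CC(=O)CC(=O)[C@@](C)(C/C=C(\C)CCC=C(C)C)C(=O)OC
F4 | step 12 | 1-[5,7-dihydroxy-6-(hydroxymethyl)-2,2-dimethyl-2H-chromen-8-yl]butan-1-one | CCCC(=O)c1c(O)c(CO)c(O)c2C=CC(C)(C)Oc12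
F5 | step 6 | 1-[5,7-bis(methoxymethoxy)-2,2-dimethyl-2H-chromen-8-yl]butan-1-ol (racemic) | CCCC(O)c1c(OCOC)cc(OCOC)c2C=CC(C)(C)Oc12
F6 | step 6 | 8-(1-hydroxybutyl)-5,7-bis(methoxymethoxy)-2,2-dimethyl-2H-chromene-6-carbaldehyde (racemic) | CCCC(O)c1c(OCOC)c(C=O)c(OCOC)c2C=CC(C)(C)Oc12
F7 | step 7 | 6-(dimethoxymethyl)-5,7-bis(methoxymethoxy)-2,2-dimethyl-2H-chromene | CC1(C)C=Cc2c(OCOC)c(C(OC)OC)c(OCOC)cc2O1
F8 | step 7 | 1-[6-(dimethoxymethyl)-5,7-bis(methoxymethoxy)-2,2-dimethyl-2H-chromen-8-yl]butan-1-ol (racemic) | CCCC(O)c1c(OCOC)c(C(OC)OC)c(OCOC)c2C=CC(C)(C)Oc12
F9 | step 7 | 1-[6-(dimethoxymethyl)-5,7-bis(methoxymethoxy)-2,2-dimethyl-2H-chromen-8-yl]butan-1-one | CCCC(=O)c1c(OCOC)c(C(OC)OC)c(OCOC)c2C=CC(C)(C)Oc12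
A1 | alternative 1 | (4R)-2-acetyl-4-[(2E)-3,7-dimethylocta-2,6-dien-1-yl]-3,5-dihydroxy-6-{[4-hydroxy-2-oxo-6-(2-oxopentyl)-2H-pyran-3-yl]methyl}-4-methylcyclohexa-2,5-dien-1-one | CCCC(=O)CC1=CC(O)=C(CC2=C(O)[C@@](C)(C/C=C(\C)CCC=C(C)C)C(O)=C(C(C)=O)C2=O)C(=O)O1
A2 | alternative 1 | (4R)-2-acetyl-6-[(3-butanoyl-2,4,6-trihydroxyphenyl)methyl]-4-[(2E)-3,7-dimethylocta-2,6-dien-1-yl]-3,5-dihydroxy-4-methylcyclohexa-2,5-dien-1-one | CCCC(=O)c1c(O)c(CC2=C(O)[C@@](C)(C/C=C(\C)CCC=C(C)C)C(O)=C(C(C)=O)C2=O)c(O)cc1O
A3 | alternative 2 | dimethyl 2-[(2E)-3,7-dimethylocta-2,6-dien-1-yl]-2-methylpropanedioate | COC(=O)C(C)(C/C=C(\C)CCC=C(C)C)C(=O)OC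
A4 | alternative 2 | methyl (2S)-7-[5,7-bis(methoxymethoxy)-2,2-dimethyl-2H-chromen-6-yl]-2-[(2E)-3,7-dimethylocta-2,6-dien-1-yl]-2-methyl-3,5-dioxoheptanoate | COC(=O)[C@@](C)(C/C=C(\C)CCC=C(C)C)C(=O)CC(=O)CCc1c(OCOC)cc2OC(C)(C)C=Cc2c1OCOC
A5 | alternative 2 | (4S)-6-{[5,7-bis(methoxymethoxy)-2,2-dimethyl-2H-chromen-6-yl]methyl}-4-[(2E)-3,7-dimethylocta-2,6-dien-1-yl]-3,5-dihydroxy-4-methylcyclohexa-2,5-dien-1-one | COCOc1cc2OC(C)(C)C=Cc2c(OCOC)c1CC1=C(O)[C@@](C)(C/C=C(\C)CCC=C(C)C)C(O)=CC1=O
A6 | alternative 3 | (3R)-3-[(2E)-3,7-dimethylocta-2,6-dien-1-yl]-3-methyl-6-(2-oxopropyl)-2H-pyran-2,4(3H)-dione | CC(=O)CC1=CC(=O)[C@@](C)(C/C=C(\C)CCC=C(C)C)C(=O)O1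
A7 | alternative 3 | (4R)-2-acetyl-4-[(2E)-3,7-dimethylocta-2,6-dien-1-yl]-3,5-dihydroxy-4-methylcyclohexa-2,5-dien-1-one | C1=C(O)[C@@](C)(C/C=C(\C)CCC=C(C)C)C(O)=C(C(C)=O)C1=O
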